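## The problem

Compound 25 is a 1‑aryl‑1,2‑dihydronaphthalene lignan. Carbocycle ring B (C1–C4, C4a, C8a) is fused to benzo ring A and carries, on consecutive carbons, the 4‑hydroxy‑3‑methoxyphenyl group (C1), CH2OAc (C9 on C2), CHO (C10 on C3) and the C3=C4 double bond conjugated with ring A. Ring A is oxygenated at C7 (OH) and C8 (OMe), so C1 is bonded to the ring carbon flanked by a methoxy group. An electrophilic closure of ring B onto a 3,4‑dioxygenated arene would go para to oxygen and give the 6,7‑pattern instead. There are two stereocenters, (1S) and (2R), trans to each other. C1 is a diarylmethine without an acidifying group and must be set absolutely. C2 can be equilibrated while C9 is a carbonyl carbon: once C3=C4 carries a C3 substituent, the peri C8 methoxy group pushes the C1 aryl group pseudo‑axial and allylic strain pushes the C2 substituent pseudo‑axial, so C1 can dictate trans‑C2 under thermodynamic control. A proton or hydride delivered from outside to an sp2 C2 would arrive anti to the C1 aryl group and give the cis isomer, so C2 should not be set by kinetic protonation. Sensitive features are the enal, the primary acetate beside it (C9 and C10 must end at different oxidation levels), two free phenols, and a dihydronaphthalene that aromatises on oxidation or on loss of acetic acid. The feature that invites the key step is that ring A is joined to the chain C1–C4 through the adjacent carbons C8a and C4a, with the methoxy group next to C8a. This is the adduct of a 3‑methoxyaryne with a 1,3‑diene, in the orientation where the nucleophilic diene terminus (C4) has bonded to the aryne carbon remote from the methoxy group.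

## Retrosynthesis

Locants C1–C10 of the target are used for all ring‑B intermediates.

**Phenols and acetate last (25 ⇐ 24 ⇐ 23).** The two O–benzyl bonds and the acetate C–O bond are cut first. Benzyl ethers are preferred over silyl or acetal groups because they survive butyllithium, fluoride, LiAlH4 and palladium. They can be removed by BCl3 at low temperature without touching the alkene, which hydrogenolysis would not spare. Acetylation of hydroxy enal 23 precedes debenzylation so that the phenols never compete for the acylating agent. The forward steps ask only for chemoselectivity.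

**C9 and C10 from two carbonyl carbons (23 ⇐ 22 ⇐ 21).** No skeletal bond is cut. Both one‑carbon substituents are traced to diol 22 and from there to imide ester 21, in which C9 is the imide carbonyl and C10 an ester. Carrying an aldehyde through the sequence would need protection. The diol needs none, because C10–OH is allylic and conjugated with ring A and is the only alcohol that MnO2 oxidises. The forward reduction must be 1,2 at the conjugated ester.

**C2 as a thermodynamic centre (21 ⇐ 20).** The retron is a prototropic shift: C3=C4 and C2–H of 21 go back to C2=C3 and C4H2 in 20. This removes C2 as a stereocenter and exposes the substitution pattern of a diene adduct (sp2 C2 and C3). The neighbouring option, a C3 ketone with C2 set on hydrolysis of an enol ether, was put aside for two reasons. Protonation of an sp2 C2 occurs anti to the C1 aryl group and leads to the cis series. A C3 ketone also lacks the allylic strain that makes trans clearly favoured. In 21 both the peri methoxy group and the C3 ester enforce the trans‑diaxial arrangement, and C2–H is acidic (α to the imide, allylic). The forward step must remove C4–H and not C1–H.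

**C10 by carbonylation (20 ⇐ 19 ⇐ 17).** The C3–C10 bond is cut to enol triflate 19 and carbon monoxide, and the triflate is traced to silyl enol ether 17. The enol oxygen left at C3 by a 2‑silyloxy diene is thus exchanged for the missing carbon without passing through a ketone, so the C2=C3 position fixed by the cycloaddition is never lost. The forward steps need a fluoride‑mediated Si‑to‑Tf exchange and carbonylation of a tetrasubstituted triflate.

**Ring B by aryne cycloaddition (17 ⇐ 16 + 15; 16 from 8).** C4–C4a and C1–C8a are cut together. Cutting C1–C8a alone (cationic closure) would give the wrong ring‑A pattern. Cutting C1–C2 or C2–C3 alone would require a 1,2,3,4‑tetrasubstituted ring A built beforehand. The double cut gives two 1,2,4‑trisubstituted benzenes: aryne 16 (from silyl triflate 8) and diene 15, whose C2 acyl group carries C9 and a chiral oxazolidinone. The forward reaction must deliver regiochemistry (C4 to C4a), facial selectivity at C1, and [4+2] selectivity over [2+2] addition and desilylation.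

**Diene (15 ⇐ 14 ⇐ 12 + 13; 12 ⇐ 9 + 10).** The O–Si bond, the C1=C2 bond (Knoevenagel condensation of O‑benzylvanillin 13 with β‑keto imide 12) and the N–acyl bond (oxazolidinone 9 with acetylketene from dioxinone 10) are cut in turn. The condensation must give the Z isomer, so that the aryl group sits on the outside of the diene.

**Aryne precursor (8 ⇐ 6 ⇐ 2 ⇐ 1).** The C–Si bond is cut to the carbamate of catalogue phenol 1. The carbon between the carbamate and methoxy oxygens is the one that directed metalation selects, and it is the carbon that must become C8a.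

## Roads not taken

Alternative 1: Ring B would be cut at C2–C3 and C1–C8a. Enyne A1, a 3‑arylpropargyl cinnamyl ether, would be treated with a cationic monovalent gold complex made from DTBM‑SEGPHOS(AuCl)2 (ligand enantiomer chosen for the drawn configuration of A2) and AgSbF6. The activated alkyne is attacked by alkene carbon C2 at C3, and the benzylic cation at C1 is captured by ring A at C8a, giving the dihydrofuran‑fused dihydronaphthalene A2.
- Merits: the step is catalytic in the chiral source, sets C1 and C2 together, and gives the trans relation stereospecifically from the E alkene. C9 and C10 are already in place as ether carbons.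
- Weak points: the arene closure must occur ortho to the alkyne at the carbon flanked by the methoxy group, although the other ortho carbon (C5) is para to that methoxy group and less hindered. A2 therefore carries a C5 bromide as a blocking group, which must later be removed beside a styrene‑type alkene. The cyclic ether must then be oxidised at C10 and opened to separate C9–OAc from C10=O, which costs about as many steps as the present endgame. Enantioselectivity of this cyclisation class depends strongly on the substrate.
- Comparison: Alternative 1 is better in stereochemical economy, with no auxiliary and both centres set in one catalytic step. The chosen plan sets against this a regiochemistry that comes from the polarisation of the two partners without a blocking group. It also gives C9 and C10 at distinguishable carbonyl levels, and a C1 epimer that is a separable diastereomer and not an enantiomeric impurity.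

Alternative 2: The cut is at C2–C3, with C3–C9 formed temporarily. The α‑diazo‑β‑keto ester A3, which already contains the C1 stereocenter and a vinyl group (C2=C9), would form a copper carbenoid with [Cu(MeCN)4]PF6 (monovalent copper) and a chiral bis(oxazoline). Addition across the vinyl group closes ring B and a fused cyclopropane, giving A4. Later opening of the doubly activated cyclopropane at C9 by an oxygen nucleophile installs C9–O.
- Merits: intramolecular cyclopropanation of diazo keto esters is dependable for six‑membered ketones. C2 is set kinetically in the ring‑forming step, under the influence of C1. The strain‑release opening delivers the C9 oxygen directly.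
- Weak points: A3 needs an enantioenriched diaryl(vinyl)methane centre, which isomerises easily to the conjugated alkene. It also needs a ring A bearing ortho acyl and ortho benzylic substituents next to two oxygens, which is a long preparation. The carbenoid can also attack the electron‑rich aryl rings. After A4, the C4 ketone must be reduced and eliminated and the ester lowered to the aldehyde.
- Comparison: Alternative 2 fixes C2 by a kinetic, ring‑forming event, where the chosen plan relies on equilibration. The chosen plan answers with a far shorter access to both fragments and with C1 created in the same step that builds ring B, so no fragile stereocenter is carried.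

Alternative 3: The cut is at C1–C2. In aldehyde A5, anodic two‑electron oxidation of the free 4‑hydroxy‑3‑methoxyphenyl group would give a para‑quinone methide at C1. The enamine formed from the C9 aldehyde and a chiral diarylprolinol silyl ether would add through C2 to C1 and close ring B, giving A6.
- Merits: the pendant phenol is used unprotected as the activating group. The stereocontrol is organocatalytic. The product aldehyde is epimerisable at C2, so trans is accessible.
- Weak points: the amine catalyst and the enamine are themselves oxidisable at the anode. The aldehyde of A5 is β,γ‑unsaturated, so dienamine formation and alkene migration compete. The trisubstituted alkene of A5 must be made with ring A cis to C2. A6 has the oxidation levels of C9 and C10 reversed with respect to the target, which costs a four‑step redox exchange.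
- Comparison: Alternative 3 is shorter in protecting groups and catalytic in chirality. The chosen plan relies on a single, mechanistically simple bond‑forming event whose partners are made in three steps each, and it places the correct oxidation levels at C9 and C10 from the start.

Key step: step 7

Assumption (chemistry): in the metal‑free cycloaddition the imide of 15 is taken to react through its conformer with opposed carbonyl dipoles. The two enantiomers of 9 are equally available, and the route is written for whichever leaves open the diene face that gives (1S).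

Step 1
Reactants: 1 4-(benzyloxy)-3-methoxyphenol
Product: 2 4-(benzyloxy)-3-methoxyphenyl N-isopropylcarbamate
Conditions: i-PrNCO, Et3N (cat.), CH2Cl2, 23 °C
Reagents that add atoms: isopropyl isocyanate, CC(C)N=C=O
Why: Addition of the phenol O–H to the isocyanate (carbamoylation) installs a directing group that can later be removed with mild base.

Step 2
Reactants: 2 4-(benzyloxy)-3-methoxyphenyl N-isopropylcarbamate
Product: 6 4-(benzyloxy)-3-methoxy-2-(trimethylsilyl)phenyl N-isopropylcarbamate, via N-silyl carbamate 3 (not isolated), via aryllithium 4 (not isolated), via bis-silyl carbamate 5 (not isolated)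
Conditions: TBSOTf, TMEDA, Et2O, 0 to 23 °C; n-BuLi, TMEDA, −78 °C; TMSCl, −78 to 23 °C; aq. NaHSO4
Reagents that add atoms: chlorotrimethylsilane, C[Si](C)(C)Cl
Why: Directed ortho-metalation: after in situ N-silylation the carbamate and the methoxy group together direct lithiation to the carbon between them, the aryllithium is silylated, and the N-silyl group is lost on acidic work-up.

Step 3
Reactants: 6 4-(benzyloxy)-3-methoxy-2-(trimethylsilyl)phenyl N-isopropylcarbamate
Product: 8 4-(benzyloxy)-3-methoxy-2-(trimethylsilyl)phenyl trifluoromethanesulfonate, via silylphenoxide 7 (not isolated)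
Conditions: DBU, Et2NH, MeCN, 40 °C; then PhNTf2, 23 °C
Reagents that add atoms: N-phenylbis(trifluoromethanesulfonimide), O=S(=O)(N(c1ccccc1)S(=O)(=O)C(F)(F)F)C(F)(F)F
Why: Base-induced E1cB cleavage of the N-monosubstituted carbamate (the isocyanate is trapped by Et2NH) frees the phenoxide, which is O-triflated in the same flask.

Step 4
Reactants: 9 4-benzyloxazolidin-2-one (the enantiomer that gives 1S in step 7); 10 2,2,6-trimethyl-4H-1,3-dioxin-4-one
Product: 12 4-benzyl-3-(3-oxobutanoyl)oxazolidin-2-one, via acetylketene 11 (not isolated)
Conditions: xylenes, 140 °C, acetone distilled off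
Reagents that add atoms: none
Why: Thermal retro-[4+2] fragmentation of the dioxinone releases acetylketene, which acylates the carbamate nitrogen (acetoacetylation).

Step 5
Reactants: 12 4-benzyl-3-(3-oxobutanoyl)oxazolidin-2-one; 13 4-(benzyloxy)-3-methoxybenzaldehyde
Product: 14 4-benzyl-3-[(2Z)-2-[4-(benzyloxy)-3-methoxybenzylidene]-3-oxobutanoyl]oxazolidin-2-one
Conditions: piperidine (cat.), AcOH (cat.), toluene, reflux, azeotropic removal of water
Reagents that add atoms: none
Why: Knoevenagel condensation; under these reversible conditions the isomer with the aryl group trans to the coplanar acetyl group and cis to the twisted imide (Z) should prevail, which is the geometry the diene needs.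

Step 6
Reactants: 14 4-benzyl-3-[(2Z)-2-[4-(benzyloxy)-3-methoxybenzylidene]-3-oxobutanoyl]oxazolidin-2-one
Product: 15 4-benzyl-3-[(2Z)-2-[4-(benzyloxy)-3-methoxybenzylidene]-3-[(triisopropylsilyl)oxy]but-3-enoyl]oxazolidin-2-one
Conditions: TIPSOTf, Et3N, CH2Cl2, 0 °C
Reagents that add atoms: triisopropylsilyl trifluoromethanesulfonate, CC(C)[Si](OS(=O)(=O)C(F)(F)F)(C(C)C)C(C)C
Why: Soft enolisation and O-silylation of the methyl ketone, the only enolisable position, gives the 2-silyloxy diene; the triisopropylsilyl group is chosen for its resistance to fluoride in the next step.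

Step 7
Reactants: 8 4-(benzyloxy)-3-methoxy-2-(trimethylsilyl)phenyl trifluoromethanesulfonate; 15 4-benzyl-3-[(2Z)-2-[4-(benzyloxy)-3-methoxybenzylidene]-3-[(triisopropylsilyl)oxy]but-3-enoyl]oxazolidin-2-one
Product: 17 4-benzyl-3-{(1S)-7-(benzyloxy)-1-[4-(benzyloxy)-3-methoxyphenyl]-8-methoxy-3-[(triisopropylsilyl)oxy]-1,4-dihydronaphthalene-2-carbonyl}oxazolidin-2-one, via aryne 16 (not isolated)
Conditions: CsF, MeCN, 23 °C, slow addition of 8 (1.5 equiv)
Reagents that add atoms: none
Why: Fluoride removes the trimethylsilyl group of 8 with loss of triflate, and the aryne 16 so formed is taken up by the s-cis conformer of 15 in a concerted but asynchronous [4+2] cycloaddition; the closest known reaction type is the Diels–Alder reaction of fluoride-generated arynes with acyclic dienes, including silyloxy dienes and dienes bearing an acyl auxiliary. Ring B closes as a six-membered ring in this single cycloaddition, C4–C4a forming ahead of C1–C8a. The regiochemistry follows from matched polarisation: the C8 methoxy group makes the aryne carbon remote from it the electrophilic one, this carbon takes the nucleophilic CH2 terminus of the silyl enol ether, and the developing aryl anion next to the methoxy group closes on the benzylidene carbon, the β-carbon of the acyl-substituted alkene. The only new stereocenter is C1; because the Z diene carries its aryl group on the outside, that group ends on the ring face from which the aryne arrived, so C1 is decided by which diene face is attacked. That face is chosen by the auxiliary: the imide is twisted out of the diene plane, its ring carbonyl covers one face of C1–C2, and the 4-benzyl group, which avoids the triisopropylsilyloxy side, decides which rotamer and hence which face, the enantiomer of the auxiliary being chosen to leave open the face that gives (1S). A C1 epimer, if formed, is a diastereomer and can be removed by chromatography. The step also needs [4+2] selectivity over [2+2] addition and desilylation: the enol ether has no allylic hydrogen for an ene reaction, the triisopropylsilyl group resists CsF, and slow addition of 8 keeps the aryne concentration low.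

Step 8
Reactants: 17 4-benzyl-3-{(1S)-7-(benzyloxy)-1-[4-(benzyloxy)-3-methoxyphenyl]-8-methoxy-3-[(triisopropylsilyl)oxy]-1,4-dihydronaphthalene-2-carbonyl}oxazolidin-2-one
Product: 19 4-benzyl-3-{(1S)-7-(benzyloxy)-1-[4-(benzyloxy)-3-methoxyphenyl]-8-methoxy-3-[(trifluoromethanesulfonyl)oxy]-1,4-dihydronaphthalene-2-carbonyl}oxazolidin-2-one, via caesium enolate 18 (not isolated)
Conditions: CsF, PhNTf2, DME, 23 °C
Reagents that add atoms: N-phenylbis(trifluoromethanesulfonimide), O=S(=O)(N(c1ccccc1)S(=O)(=O)C(F)(F)F)C(F)(F)F
Why: Fluoride-induced cleavage of the silyl enol ether in the presence of the triflimide traps the regiodefined enolate on oxygen (silyl enol ether to enol triflate exchange), so the C2=C3 position fixed by the cycloaddition is retained.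

Step 9
Reactants: 19 4-benzyl-3-{(1S)-7-(benzyloxy)-1-[4-(benzyloxy)-3-methoxyphenyl]-8-methoxy-3-[(trifluoromethanesulfonyl)oxy]-1,4-dihydronaphthalene-2-carbonyl}oxazolidin-2-one
Product: 20 methyl (1S)-7-(benzyloxy)-1-[4-(benzyloxy)-3-methoxyphenyl]-2-(4-benzyl-2-oxooxazolidine-3-carbonyl)-8-methoxy-1,4-dihydronaphthalene-3-carboxylate
Conditions: Pd(OAc)2 (cat.), dppp, CO (1 atm), MeOH, Et3N, DMF, 60 °C
Reagents that add atoms: carbon monoxide, [C-]#[O+]; methanol, CO
Why: Palladium-catalysed alkoxycarbonylation of an enol triflate (oxidative addition to zerovalent palladium, CO insertion, methanolysis) introduces C10; the electron-poor triflate of a β-keto acyl system undergoes oxidative addition readily.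

Step 10
Reactants: 20 methyl (1S)-7-(benzyloxy)-1-[4-(benzyloxy)-3-methoxyphenyl]-2-(4-benzyl-2-oxooxazolidine-3-carbonyl)-8-methoxy-1,4-dihydronaphthalene-3-carboxylate
Product: 21 methyl (1S,2R)-7-(benzyloxy)-1-[4-(benzyloxy)-3-methoxyphenyl]-2-(4-benzyl-2-oxooxazolidine-3-carbonyl)-8-methoxy-1,2-dihydronaphthalene-3-carboxylate
Conditions: DBU, toluene (degassed), 23 °C
Reagents that add atoms: none
Why: Base-mediated prototropic shift through the imide dienolate: the accessible C4–H is removed and C2 is reprotonated, which moves the alkene into conjugation with ring A and the ester. C2 is set under thermodynamic control, the cis epimer returning through the dienolate until the trans-diaxial isomer is reached (aryl pseudo-axial because of the C8 methoxy group, acyl pseudo-axial because of the C3 ester); its C2–H lies near the ring plane and is no longer removed.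

Step 11
Reactants: 21 methyl (1S,2R)-7-(benzyloxy)-1-[4-(benzyloxy)-3-methoxyphenyl]-2-(4-benzyl-2-oxooxazolidine-3-carbonyl)-8-methoxy-1,2-dihydronaphthalene-3-carboxylate
Product: 22 [(1S,2R)-7-(benzyloxy)-1-[4-(benzyloxy)-3-methoxyphenyl]-8-methoxy-1,2-dihydronaphthalene-2,3-diyl]dimethanol
Conditions: LiAlH4, THF, −20 to 0 °C
Reagents that add atoms: none
Why: Hydride reduction cleaves the imide at its exocyclic carbonyl to the C9 alcohol (releasing the auxiliary) and reduces the conjugated ester 1,2 to the C10 allylic alcohol; after reduction neither stereocenter is acidified.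

Step 12
Reactants: 22 [(1S,2R)-7-(benzyloxy)-1-[4-(benzyloxy)-3-methoxyphenyl]-8-methoxy-1,2-dihydronaphthalene-2,3-diyl]dimethanol
Product: 23 (1S,2R)-7-(benzyloxy)-1-[4-(benzyloxy)-3-methoxyphenyl]-2-(hydroxymethyl)-8-methoxy-1,2-dihydronaphthalene-3-carbaldehyde
Conditions: MnO2, CH2Cl2, 23 °C
Reagents that add atoms: none
Why: Chemoselective oxidation of the allylic C10 alcohol, which is conjugated with ring A, by manganese dioxide; the saturated C9 alcohol is left untouched.

Step 13
Reactants: 23 (1S,2R)-7-(benzyloxy)-1-[4-(benzyloxy)-3-methoxyphenyl]-2-(hydroxymethyl)-8-methoxy-1,2-dihydronaphthalene-3-carbaldehyde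
Product: 24 [(1S,2R)-7-(benzyloxy)-1-[4-(benzyloxy)-3-methoxyphenyl]-3-formyl-8-methoxy-1,2-dihydronaphthalen-2-yl]methyl acetate
Conditions: Ac2O, pyridine, DMAP (cat.), CH2Cl2, 0 °C
Reagents that add atoms: acetic anhydride, CC(=O)OC(C)=O
Why: O-acylation of the only free hydroxyl group under mild base.

Step 14
Reactants: 24 [(1S,2R)-7-(benzyloxy)-1-[4-(benzyloxy)-3-methoxyphenyl]-3-formyl-8-methoxy-1,2-dihydronaphthalen-2-yl]methyl acetate
Product: 25 [(1S,2R)-3-formyl-7-hydroxy-1-(4-hydroxy-3-methoxyphenyl)-8-methoxy-1,2-dihydronaphthalen-2-yl]methyl acetate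
Conditions: BCl3, C6HMe5, CH2Cl2, −78 °C
Reagents that add atoms: none
Why: Lewis-acid cleavage of the two aryl benzyl ethers with pentamethylbenzene as a non-basic scavenger of the benzyl cation; alkene, enal, acetate and methyl ethers are expected to survive at this temperature.

## Compound list

1 | 4-(benzyloxy)-3-methoxyphenol | COc1cc(O)ccc1OCc1ccccc1 | starting material
2 | 4-(benzyloxy)-3-methoxyphenyl N-isopropylcarbamate | COc1cc(OC(=O)NC(C)C)ccc1OCc1ccccc1 | intermediate
3 | 4-(benzyloxy)-3-methoxyphenyl N-(tert-butyldimethylsilyl)-N-isopropylcarbamate | COc1cc(OC(=O)N(C(C)C)[Si](C)(C)C(C)(C)C)ccc1OCc1ccccc1 | intermediate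
4 | 2-lithio derivative of 3 (lithium on the carbon between the carbamate and methoxy oxygens) | COc1c([Li])c(OC(=O)N(C(C)C)[Si](C)(C)C(C)(C)C)ccc1OCc1ccccc1 | intermediate
5 | 4-(benzyloxy)-3-methoxy-2-(trimethylsilyl)phenyl N-(tert-butyldimethylsilyl)-N-isopropylcarbamate | COc1c([Si](C)(C)C)c(OC(=O)N(C(C)C)[Si](C)(C)C(C)(C)C)ccc1OCc1ccccc1 | intermediate
6 | 4-(benzyloxy)-3-methoxy-2-(trimethylsilyl)phenyl N-isopropylcarbamate | COc1c([Si](C)(C)C)c(OC(=O)NC(C)C)ccc1OCc1ccccc1 | intermediate
7 | 4-(benzyloxy)-3-methoxy-2-(trimethylsilyl)phenol (present as its amidinium phenoxide) | COc1c([Si](C)(C)C)c(O)ccc1OCc1ccccc1 | intermediate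
8 | 4-(benzyloxy)-3-methoxy-2-(trimethylsilyl)phenyl trifluoromethanesulfonate | COc1c([Si](C)(C)C)c(OS(=O)(=O)C(F)(F)F)ccc1OCc1ccccc1 | intermediate
9 | 4-benzyloxazolidin-2-one (one enantiomer; auxiliary stereochemistry not shown here or in the compounds that carry it) | O=C1NC(Cc2ccccc2)CO1 | starting material
10 | 2,2,6-trimethyl-4H-1,3-dioxin-4-one | CC1=CC(=O)OC(C)(C)O1 | starting material
11 | acetylketene | CC(=O)C=C=O | intermediate
12 | 4-benzyl-3-(3-oxobutanoyl)oxazolidin-2-one | CC(=O)CC(=O)N1C(=O)OCC1Cc1ccccc1 | intermediate
13 | 4-(benzyloxy)-3-methoxybenzaldehyde | COc1cc(C=O)ccc1OCc1ccccc1 | starting material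
14 | 4-benzyl-3-[(2Z)-2-[4-(benzyloxy)-3-methoxybenzylidene]-3-oxobutanoyl]oxazolidin-2-one | CC(=O)/C(=C/c1ccc(OCc2ccccc2)c(OC)c1)C(=O)N1C(=O)OCC1Cc1ccccc1 | intermediate
15 | 4-benzyl-3-[(2Z)-2-[4-(benzyloxy)-3-methoxybenzylidene]-3-[(triisopropylsilyl)oxy]but-3-enoyl]oxazolidin-2-one | C=C(O[Si](C(C)C)(C(C)C)C(C)C)/C(=C/c1ccc(OCc2ccccc2)c(OC)c1)C(=O)N1C(=O)OCC1Cc1ccccc1 | intermediate
16 | 4-(benzyloxy)-3-methoxybenzyne (triple bond between the carbon next to C–OMe and its other neighbour) | COC1=C(OCc2ccccc2)C=CC#C1 | intermediate
17 | 4-benzyl-3-{(1S)-7-(benzyloxy)-1-[4-(benzyloxy)-3-methoxyphenyl]-8-methoxy-3-[(triisopropylsilyl)oxy]-1,4-dihydronaphthalene-2-carbonyl}oxazolidin-2-one | COc1cc([C@H]2c3c(ccc(OCc4ccccc4)c3OC)CC(O[Si](C(C)C)(C(C)C)C(C)C)=C2C(=O)N2C(=O)OCC2Cc2ccccc2)ccc1OCc1ccccc1 | intermediate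
18 | caesium (1S)-7-(benzyloxy)-1-[4-(benzyloxy)-3-methoxyphenyl]-2-(4-benzyl-2-oxooxazolidine-3-carbonyl)-8-methoxy-1,4-dihydronaphthalen-3-olate | COc1cc([C@H]2c3c(ccc(OCc4ccccc4)c3OC)CC([O-])=C2C(=O)N2C(=O)OCC2Cc2ccccc2)ccc1OCc1ccccc1.[Cs+] | intermediate
19 | 4-benzyl-3-{(1S)-7-(benzyloxy)-1-[4-(benzyloxy)-3-methoxyphenyl]-8-methoxy-3-[(trifluoromethanesulfonyl)oxy]-1,4-dihydronaphthalene-2-carbonyl}oxazolidin-2-one | COc1cc([C@H]2c3c(ccc(OCc4ccccc4)c3OC)CC(OS(=O)(=O)C(F)(F)F)=C2C(=O)N2C(=O)OCC2Cc2ccccc2)ccc1OCc1ccccc1 | intermediate
20 | methyl (1S)-7-(benzyloxy)-1-[4-(benzyloxy)-3-methoxyphenyl]-2-(4-benzyl-2-oxooxazolidine-3-carbonyl)-8-methoxy-1,4-dihydronaphthalene-3-carboxylate | COc1cc([C@H]2c3c(ccc(OCc4ccccc4)c3OC)CC(C(=O)OC)=C2C(=O)N2C(=O)OCC2Cc2ccccc2)ccc1OCc1ccccc1 | intermediate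
21 | methyl (1S,2R)-7-(benzyloxy)-1-[4-(benzyloxy)-3-methoxyphenyl]-2-(4-benzyl-2-oxooxazolidine-3-carbonyl)-8-methoxy-1,2-dihydronaphthalene-3-carboxylate | COc1cc([C@H]2c3c(ccc(OCc4ccccc4)c3OC)C=C(C(=O)OC)[C@@H]2C(=O)N2C(=O)OCC2Cc2ccccc2)ccc1OCc1ccccc1 | intermediate
22 | [(1S,2R)-7-(benzyloxy)-1-[4-(benzyloxy)-3-methoxyphenyl]-8-methoxy-1,2-dihydronaphthalene-2,3-diyl]dimethanol | COc1cc([C@H]2c3c(ccc(OCc4ccccc4)c3OC)C=C(CO)[C@@H]2CO)ccc1OCc1ccccc1 | intermediate
23 | (1S,2R)-7-(benzyloxy)-1-[4-(benzyloxy)-3-methoxyphenyl]-2-(hydroxymethyl)-8-methoxy-1,2-dihydronaphthalene-3-carbaldehyde | COc1cc([C@H]2c3c(ccc(OCc4ccccc4)c3OC)C=C(C=O)[C@@H]2CO)ccc1OCc1ccccc1 | intermediate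
24 | [(1S,2R)-7-(benzyloxy)-1-[4-(benzyloxy)-3-methoxyphenyl]-3-formyl-8-methoxy-1,2-dihydronaphthalen-2-yl]methyl acetate | COc1cc([C@H]2c3c(ccc(OCc4ccccc4)c3OC)C=C(C=O)[C@@H]2COC(C)=O)ccc1OCc1ccccc1 | intermediate
25 | [(1S,2R)-3-formyl-7-hydroxy-1-(4-hydroxy-3-methoxyphenyl)-8-methoxy-1,2-dihydronaphthalen-2-yl]methyl acetate | COc1cc([C@H]2c3c(ccc(O)c3OC)C=C(C=O)[C@@H]2COC(C)=O)ccc1O | target

## Step count and least certain steps

Total step count: 14. Longest linear sequence: 11 steps (steps 4–14 from 9; the aryne branch, steps 1–3, joins at step 7 and is equally long).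

**Step 7 (key step).** The most likely failures are weak facial discrimination at ambient temperature and fluoride attack on the enol silyl group before cycloaddition. The first arises because the twisted imide holds its stereocenter far from C1 when the carbonyl dipoles are opposed. A low ratio costs material only, since the C1 epimers are separable diastereomers. The second would stop the cycloaddition. The fallback generates the aryne without fluoride and at low temperature. From carbamate 2, the N-silylation and ortho-lithiation of step 2 are repeated with an iodine quench to give 4-(benzyloxy)-2-iodo-3-methoxyphenyl N-isopropylcarbamate F1. Cleavage with DBU/Et2NH and triflation with PhNTf2, as in step 3, give 4-(benzyloxy)-2-iodo-3-methoxyphenyl trifluoromethanesulfonate F2. Treatment of F2 with i-PrMgCl·LiCl in THF at −78 °C in the presence of diene 15 (iodine–magnesium exchange, then loss of the magnesium triflate) releases the same aryne 16, and the route is rejoined at 17. Because the magnesium ion can bind the imide, the sense of induction would have to be confirmed again and the enantiomer of 9 chosen accordingly.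

**Step 10.** The most likely failure is loss of configurational integrity at C1. In 20 the C1–H is vinylogous to the C3 ester, and its removal would compete with removal of C4–H if the imide dienolate forms slowly. Oxidative aromatisation of the dienolate by traces of oxygen is the second danger. The fallback masks the C3 carbonyl during the shift. From enol triflate 19, palladium-catalysed hydroxycarbonylation (Pd(OAc)2, dppf, CO, KOAc, DMSO, 60 °C) gives (1S)-7-(benzyloxy)-1-[4-(benzyloxy)-3-methoxyphenyl]-2-(4-benzyl-2-oxooxazolidine-3-carbonyl)-8-methoxy-1,4-dihydronaphthalene-3-carboxylic acid F3. As its carboxylate the C3 group no longer acidifies C1–H, so DBU can only remove C4–H, and the shift gives (1S,2R)-7-(benzyloxy)-1-[4-(benzyloxy)-3-methoxyphenyl]-2-(4-benzyl-2-oxooxazolidine-3-carbonyl)-8-methoxy-1,2-dihydronaphthalene-3-carboxylic acid F4. Methylation with TMSCHN2 in MeOH/toluene returns to 21.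

**Step 14.** The most likely failure is Lewis-acid attack on the acetate (acyl cleavage) or benzyl transfer to the electron-rich rings while the aldehyde ties up BCl3. The fallback changes the order and the acylation method. From hydroxy enal 23, debenzylation with BCl3/C6HMe5 is carried out first to give (1S,2R)-7-hydroxy-1-(4-hydroxy-3-methoxyphenyl)-2-(hydroxymethyl)-8-methoxy-1,2-dihydronaphthalene-3-carbaldehyde F5. The primary aliphatic alcohol is then acetylated in the presence of the two phenols with a lipase (Candida antarctica lipase B, vinyl acetate, t-BuOMe), which gives 25 directly.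

**Step 4.** The most likely failure is slow capture of acetylketene by the weakly nucleophilic carbamate nitrogen, so that self-condensation of the ketene takes over. The fallback builds the β-keto imide by C–C bond formation. From 9, n-BuLi and acetyl chloride give 3-acetyl-4-benzyloxazolidin-2-one F6. Its lithium enolate (LiHMDS, 2 equiv, THF, −78 °C) is C-acylated with acetyl chloride in a crossed Claisen condensation to give 12.

## Further compounds

F1 | step 7 | 4-(benzyloxy)-2-iodo-3-methoxyphenyl N-isopropylcarbamate | COc1c(I)c(OC(=O)NC(C)C)ccc1OCc1ccccc1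
F2 | step 7 | 4-(benzyloxy)-2-iodo-3-methoxyphenyl trifluoromethanesulfonate | COc1c(I)c(OS(=O)(=O)C(F)(F)F)ccc1OCc1ccccc1
F3 | step 10 | (1S)-7-(benzyloxy)-1-[4-(benzyloxy)-3-methoxyphenyl]-2-(4-benzyl-2-oxooxazolidine-3-carbonyl)-8-methoxy-1,4-dihydronaphthalene-3-carboxylic acid | COc1cc([C@H]2c3c(ccc(OCc4ccccc4)c3OC)CC(C(=O)O)=C2C(=O)N2C(=O)OCC2Cc2ccccc2)ccc1OCc1ccccc1
F4 | step 10 | (1S,2R)-7-(benzyloxy)-1-[4-(benzyloxy)-3-methoxyphenyl]-2-(4-benzyl-2-oxooxazolidine-3-carbonyl)-8-methoxy-1,2-dihydronaphthalene-3-carboxylic acid | COc1cc([C@H]2c3c(ccc(OCc4ccccc4)c3OC)C=C(C(=O)O)[C@@H]2C(=O)N2C(=O)OCC2Cc2ccccc2)ccc1OCc1ccccc1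
F5 | step 14 | (1S,2R)-7-hydroxy-1-(4-hydroxy-3-methoxyphenyl)-2-(hydroxymethyl)-8-methoxy-1,2-dihydronaphthalene-3-carbaldehyde | COc1cc([C@H]2c3c(ccc(O)c3OC)C=C(C=O)[C@@H]2CO)ccc1O
F6 | step 4 | 3-acetyl-4-benzyloxazolidin-2-one | CC(=O)N1C(=O)OCC1Cc1ccccc1
A1 | alternative 1 | 4-[(E)-3-{[3-(4-acetoxy-2-bromo-5-methoxyphenyl)prop-2-yn-1-yl]oxy}prop-1-en-1-yl]-2-methoxyphenyl acetate | COc1cc(/C=C/COCC#Cc2cc(OC)c(OC(C)=O)cc2Br)ccc1OC(C)=O
A2 | alternative 1 | dihydrofuran-fused trans-1-aryl-1,2-dihydronaphthalene (C5 bromide, aryl acetates) | COc1cc([C@H]2c3c(c(Br)cc(OC(C)=O)c3OC)C=C5[C@@H]2COC5)ccc1OC(C)=O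
A3 | alternative 2 | methyl 2-diazo-3-oxo-3-{4-[(tert-butyldimethylsilyl)oxy]-3-methoxy-2-[(1S)-1-{4-[(tert-butyldimethylsilyl)oxy]-3-methoxyphenyl}prop-2-en-1-yl]phenyl}propanoate | COc1cc([C@H](C=C)c2c(ccc(O[Si](C)(C)C(C)(C)C)c2OC)C(=O)C(=[N+]=[N-])C(=O)OC)ccc1O[Si](C)(C)C(C)(C)C
A4 | alternative 2 | cyclopropane-fused 4-oxotetralin-3-carboxylate (TBS ethers) | COc1cc([C@H]2c3c(ccc(O[Si](C)(C)C(C)(C)C)c3OC)C(=O)[C@]4(C(=O)OC)C[C@H]24)ccc1O[Si](C)(C)C(C)(C)C
A5 | alternative 3 | (3E)-4-{4-[(tert-butyldimethylsilyl)oxy]-2-(4-hydroxy-3-methoxybenzyl)-3-methoxyphenyl}-3-{[(tert-butyldimethylsilyl)oxy]methyl}but-3-enal (ring A cis to C2) | COc1cc(Cc2c(/C=C(/CO[Si](C)(C)C(C)(C)C)CC=O)ccc(O[Si](C)(C)C(C)(C)C)c2OC)ccc1O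
A6 | alternative 3 | trans-1-(4-hydroxy-3-methoxyphenyl)-3-(silyloxymethyl)-1,2-dihydronaphthalene-2-carbaldehyde (TBS ethers) | COc1cc([C@H]2c3c(ccc(O[Si](C)(C)C(C)(C)C)c3OC)C=C(CO[Si](C)(C)C(C)(C)C)[C@@H]2C=O)ccc1O
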